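(The runs are simulated with made-up constants; scatter was added.)

- The easy step comes first: substrate turns to intermediate and intermediate to product, so in a closed run whatever the two readings do not account for is substrate.

all flasks: free catalyst 2.4 mM; impurity 0.45 mM

|  | substrate | remark | time |
|---|---|---|---|
| eta | 0.50 M | run made earlier |  |
| zeta | 0.25 M | run made earlier |  |
| delta | 0.38 M | run made earlier |  |
| Monday's | 0.50 M | one stirred flow tank at steady state, fed with the mixture as stated, mean residence time 15 min |  |
| Friday's | 0.50 M | a tube with plug flow, the mixed feed as stated, residence time 15 min | 15 min |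
| Tuesday's | 0.50 M (fed, over 12.0 min) | all but substrate at the start; substrate goes in evenly over 12.0 min, the run ends at 15 min | 15 min |
| Wednesday's | 0.50 M | a closed flask charged with all of it at once and left for 15 min | 15 min |

| run | time / min | intermediate / % | product / % |
|---|---|---|---|
| eta | 1.33 | 17.7 | 2.9 |
| eta | 2.50 | 26.9 | 7.2 |
| eta | 4.00 | 33.6 | 15.7 |
| eta | 5.00 | 35.3 | 21.8 |
| eta | 6.00 | 35.6 | 27.6 |
| eta | 8.00 | 33.9 | 39.8 |
| eta | 10.0 | 30.3 | 50.7 |
| zeta | 1.00 | 14.1 | 1.7 |
| zeta | 1.33 | 17.3 | 2.6 |
| zeta | 2.00 | 23.1 | 5.5 |
| zeta | 3.00 | 29.9 | 9.9 |
| zeta | 5.00 | 35.6 | 21.7 |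
| zeta | 8.00 | 34.3 | 39.3 |
| zeta | 12.0 | 26.3 | 61.1 |
| delta | 1.50 | 19.4 | 3.1 |
| delta | 3.00 | 29.7 | 10.1 |
| delta | 5.00 | 35.7 | 21.4 |
| delta | 6.00 | 35.8 | 27.7 |
| delta | 8.00 | 33.8 | 39.6 |
| delta | 10.0 | 30.2 | 51.4 |
| delta | 12.0 | 26.2 | 61.1 |

(standard deviation of a reading: 0.3 percentage points)

- the stated concentrations are those of everything mixed, before any reaction; amounts are the same in each set-up
- the feed brings no volume worth counting
- the earlier runs were made in a closed, stirred flask

* the set-up with the highest amount of intermediate at the outlet or at the end, in percent of the substrate put in ("none" if the first two lie within 2 percentage points) (Monday's / Friday's / Tuesday's / Wednesday's / none)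
* amount of intermediate at the outlet or at the end, in percent of the substrate put in, Monday's
* amount of intermediate at the outlet or at the end, in percent of the substrate put in, Friday's
* amount of intermediate at the outlet or at the end, in percent of the substrate put in, Tuesday's
* amount of intermediate at the outlet or at the end, in percent of the substrate put in, Wednesday's

- **Substrate charge.** By hand, first-order steps make the percent curves independent of the charge. The runs agree: at 5.00 min intermediate reads 35.3% in eta at 0.50 M and 35.6% in zeta at 0.25 M.
- **Time.** I work with the fraction left, f = c(substrate)/charge, which falls as e^(−k·age). The last readings of eta, zeta and delta give a mean k of 0.170 min⁻¹. Late in eta, product gained per intermediate reads 0.170 min⁻¹, much the same, so I use one k for both steps, and a portion of age t holds k·t·f as intermediate.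
- **Vessel.** In Wednesday's flask and Friday's tube each portion has age 15 min, so f is 7.78% and intermediate 19.9% in both.
- **Mixing.** In Monday's tank the ages spread exponentially around the mean 15 min, so f averages to one over one plus k times that mean age, or 28.1%, and intermediate comes to 20.2%.
- **Dosing.** In Tuesday's flask the ages spread evenly from 3.00 min to 15 min, which gives 25.6%: this is the age-averaged fraction left, the mean of f over the ages of the portions. The same averaging of k·t·f gives 30.8% intermediate, so I commit to Tuesday's, ahead of Monday's by more than the margin.
- **Forecast.** It names Tuesday's, with 20% for Monday's, 19.7% for Friday's, 30.6% for Tuesday's and 19.7% for Wednesday's, on the ground that “the late feed has had less time to go on to product”. My figures for Tuesday's and Wednesday's run a little higher than its.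
- **Result.** The best is Tuesday's, with 30.4% for Tuesday's, 19.5% for Monday's, 19.4% for Friday's and 19.4% for Wednesday's.

    free catalyst + intermediate → free catalyst + product (k = 125 M⁻¹ min⁻¹)
    2 free catalyst ⇌ resting dimer (K = 148 M⁻¹, k = 70.6 M⁻¹ min⁻¹)
    free catalyst + impurity → spent catalyst (k = 76600 M⁻¹ min⁻¹)
    substrate → intermediate (k = 0.168 min⁻¹)

- The age-averaged fraction left of 25.6% stands beside 26% of substrate in Tuesday's flask, and for that flask read at 1.0 h it gives 0.0121% against 0.014%. At 15.0 min in Tuesday's flask, the half-life of substrate is 4.1 min and that of intermediate, by its pseudo-first-order step with free catalyst at 57.6% of the catalyst charged, is 4.0 min, close to each other. That intermediate half-life is short against the 15 min, and at the end Tuesday's flask holds 26.0% substrate, 43.7% product and 30.4% intermediate.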